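Numbering (germacrane type): C1 ketone, C2=C3 furanone alkene, C4=C5 ring alkene, C6 lactone carbinol, C7, C8 acyloxy carbon, C9H2, C10 quaternary carbon, C11=C13 exocyclic methylene, C12 lactone carbonyl, C14 methyl, C15 CH2OH.
Cuts, in retrosynthetic order: the C8–O acyl bond; C7–C8, which opens the nine-membered oxonine ring (O, C3, C4, C5, C6, C7, C8, C9, C10); C7=C11 and the C6–O acyl bond (butenolide); O–C3 (furanone); C3–C4 (two linear fragments).
Enabling feature: in the α-methylene lactone ring the atoms C13=C11–C7 form an allyl triad whose γ-carbon C7 carries the carbinol C8. C7–C8 is therefore the retron of an SE2′ allylation of a C8 aldehyde by a 3-(metallomethyl)butenolide (C13–metal, C11=C7). The C13 bromide and the endocyclic alkene are the helpers, and both vanish in the event itself.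
Forward order: Sonogashira union of a C4–C7/C15 iodide with a C1–C3/C8–C10/C14 alkyne, furanone ring first (5-endo-dig), butenolide ring second (ring-closing metathesis), nine-membered ring last (CrCl2 allylation), then C8 acylation and desilylation.
Stereochemistry: C10 from (R)-citramalic acid; C6 from a Sharpless kinetic resolution; C4=C5 geometry from trans-hydroalumination/iodination; C7 and C8 from the key step (face control by C6 and a chair transition state); side-chain alkene from syn-hydromagnesiation.

Key step: step 16

Remark: the C1 carbinol centre created in step 6 is carried as a mixture of epimers (left undefined in the SMILES) until step 13 turns it into the ketone.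
Assumption: all compounds marked as starting material in the list are taken as catalogue chemicals.

Step 1
Reactants: 1 tert-butyldimethyl(prop-2-yn-1-yloxy)silane; 2 acrolein
Product: 4 rac-6-[(tert-butyldimethylsilyl)oxy]hex-1-en-4-yn-3-ol, via lithium acetylide 3 (not isolated)
Conditions: n-BuLi, THF, −78 °C; then 2, −78 °C; H2O quench
Reagents that add atoms: none
Why: 1,2-addition of a lithium acetylide to an enal is fast and direct at low temperature, and the new C6 carbinol centre forms racemic and is resolved in step 2.

Step 2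
Reactants: 4 rac-6-[(tert-butyldimethylsilyl)oxy]hex-1-en-4-yn-3-ol
Product: 5 (3S)-6-[(tert-butyldimethylsilyl)oxy]hex-1-en-4-yn-3-ol
Conditions: Ti(OiPr)4 (0.2 equiv), L-(+)-diisopropyl tartrate (0.25 equiv), t-BuOOH (0.6 equiv), 4 Å MS, CH2Cl2, −20 °C
Reagents that add atoms: none
Why: In the Sharpless kinetic resolution with L-(+)-tartrate the (R)-alcohol should be epoxidised at its vinyl group much faster, so the (S)-alcohol, which has the C6 arrangement of the target, should remain when the oxidant is the limiting reagent.

Step 3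
Reactants: 5 (3S)-6-[(tert-butyldimethylsilyl)oxy]hex-1-en-4-yn-3-ol
Product: 7 (3S,4Z)-6-[(tert-butyldimethylsilyl)oxy]-5-iodohexa-1,4-dien-3-ol, via cyclic sodium alkenylalanate 6 (not isolated)
Conditions: NaAlH2(OCH2CH2OMe)2, THF, 0 °C; then I2, THF, −78 → 0 °C
Reagents that add atoms: iodine, [I][I]
Why: Hydroxyl-directed trans-hydroalumination of a propargylic alcohol places aluminium on the distal alkyne carbon C4 inside a five-membered alanate ring, and iodinolysis with retention leaves iodine cis to C6, which fixes the C4=C5 geometry.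

Step 4
Reactants: 8 (R)-citramalic acid
Product: 9 2-[(4R)-2,2,4-trimethyl-5-oxo-1,3-dioxolan-4-yl]acetic acid
Conditions: Me2C(OMe)2, p-TsOH (cat.), acetone, rt
Reagents that add atoms: 2,2-dimethoxypropane, COC(C)(C)OC
Why: Acid-catalysed acetalisation of an α-hydroxy acid gives the five-membered dioxolanone selectively, leaves the β-carboxyl group free and does not touch the quaternary centre C10.

Step 5
Reactants: 9 2-[(4R)-2,2,4-trimethyl-5-oxo-1,3-dioxolan-4-yl]acetic acid
Product: 11 (3R)-3-hydroxy-3-methyloxolan-2-one, via hydroxyethyl dioxolanone 10 (not isolated)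
Conditions: BH3·THF, THF, 0 °C → rt; H2O quench; then p-TsOH (cat.), CH2Cl2, rt
Reagents that add atoms: none
Why: Chemoselective borane reduction of a free carboxylic acid beside a lactone-type ester, followed by acid-catalysed translactonisation with loss of acetone, should give the hydroxy lactone with C10 untouched.

Step 6
Reactants: 11 (3R)-3-hydroxy-3-methyloxolan-2-one; 12 ethynylmagnesium bromide
Product: 14 (3R)-3-methylhex-5-yne-1,3,4-triol (C4 epimers), via lactol 13 (not isolated)
Conditions: iBu2AlH (2.2 equiv), CH2Cl2, −78 °C; then 12 (5 equiv), THF, −78 °C → rt; aq. Rochelle salt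
Reagents that add atoms: none
Why: Partial reduction of a lactone with iBu2AlH and Grignard addition to the ring-opened hydroxy aldehyde form a standard one-pot sequence, and the new C1 centre needs no control because it becomes the ketone in step 13.

Step 7
Reactants: 14 (3R)-3-methylhex-5-yne-1,3,4-triol
Product: 15 (3R)-3-methyl-1,4-bis[(triethylsilyl)oxy]hex-5-yn-3-ol (C4 epimers)
Conditions: Et3SiCl (2.1 equiv), imidazole, CH2Cl2, 0 °C
Reagents that add atoms: chlorotriethylsilane, CC[Si](Cl)(CC)CC
Why: Silylation discriminates by steric demand, so the primary and secondary hydroxyls are capped and the tertiary C10 hydroxyl stays free.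

Step 8
Reactants: 16 but-2-yn-1-ol
Product: 18 (2E)-2-(hydroxymethyl)but-2-enoic acid, via alkenylmagnesium chloride 17 (not isolated)
Conditions: iBuMgCl (2.3 equiv), Cp2TiCl2 (5 mol %), Et2O, 0 °C → rt; then CO2 (gas), −20 °C → rt; 1 M HCl
Reagents that add atoms: carbon dioxide, O=C=O
Why: Titanocene-catalysed hydromagnesiation of a propargylic alcohol is a syn addition that puts magnesium on the carbon next to the carbinol, and carboxylation of the alkenyl Grignard reagent with retention gives the E acid (methyl cis to CH2OH).

Step 9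
Reactants: 18 (2E)-2-(hydroxymethyl)but-2-enoic acid
Product: 20 (2E)-2-{[(tert-butyldimethylsilyl)oxy]methyl}but-2-enoic acid, via bis-silyl derivative 19 (not isolated)
Conditions: t-BuMe2SiCl (2.3 equiv), imidazole, DMF, rt; then THF–H2O, AcOH (cat.), rt
Reagents that add atoms: tert-butylchlorodimethylsilane, CC(C)(C)[Si](C)(C)Cl
Why: Exhaustive silylation followed by selective hydrolysis of the far more labile silyl ester is the usual way to protect a hydroxy acid as its silyl ether.

Step 10
Reactants: 7 (3S,4Z)-6-[(tert-butyldimethylsilyl)oxy]-5-iodohexa-1,4-dien-3-ol; 15 (3R)-3-methyl-1,4-bis[(triethylsilyl)oxy]hex-5-yn-3-ol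
Product: 21 (3S,4E,9R)-5-{[(tert-butyldimethylsilyl)oxy]methyl}-9-methyl-8,11-bis[(triethylsilyl)oxy]undeca-1,4-dien-6-yne-3,9-diol (C3 cis to C6)
Conditions: PdCl2(PPh3)2 (5 mol %), CuI (10 mol %), Et3N, THF, rt, degassed
Reagents that add atoms: none
Why: Sonogashira coupling of an alkenyl iodide proceeds at room temperature with retention of the alkene geometry and tolerates free hydroxyls and silyl ethers.

Step 11
Reactants: 21 enynol from step 10; 22 2-(bromomethyl)acrylic acid
Product: 23 C6 2-(bromomethyl)acrylate ester of 21
Conditions: DCC, DMAP (10 mol %), CH2Cl2, 0 °C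
Reagents that add atoms: none
Why: Steglich esterification acylates the only unhindered free hydroxyl (C6) with retention while the tertiary C10 hydroxyl is inert, masks C6–O against furan formation at the ynone stage, and brings in C11, C12, C13 and the bromide.

Step 12
Reactants: 23 C6 2-(bromomethyl)acrylate ester of 21
Product: 24 triol ester (23 without both triethylsilyl groups)
Conditions: PPTS (cat.), MeOH–CH2Cl2, 0 °C
Reagents that add atoms: none
Why: Triethylsilyl ethers are solvolysed by mild acid far faster than a tert-butyldimethylsilyl ether, so both should leave while the C15 ether, the ester and the bromide persist.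

Step 13
Reactants: 24 triol ester
Product: 26 (2R)-5-[(2Z,4S)-4-{[2-(bromomethyl)prop-2-enoyl]oxy}-1-[(tert-butyldimethylsilyl)oxy]hexa-2,5-dien-2-yl]-2-(2-hydroxyethyl)-2-methylfuran-3(2H)-one, via ynone 25 (not isolated)
Conditions: MnO2 (activated, excess), CH2Cl2, rt; filter; then Ph3PAuNTf2 (5 mol %), toluene, rt
Reagents that add atoms: none
Why: MnO2 oxidises only the propargylic C1 carbinol, and the monovalent gold π-acid then triggers 5-endo-dig addition of the tertiary C10 hydroxyl to C3 (cycloisomerisation of an α′-hydroxy ynone to a 3(2H)-furanone), with C10 retained because its C–O bond is not broken.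

Step 14
Reactants: 26 furanone ester
Product: 27 (2R)-5-{(1Z)-1-[(2R)-4-(bromomethyl)-5-oxo-2,5-dihydrofuran-2-yl]-3-[(tert-butyldimethylsilyl)oxy]prop-1-en-2-yl}-2-(2-hydroxyethyl)-2-methylfuran-3(2H)-one
Conditions: second-generation Hoveyda–Grubbs catalyst (10 mol %), toluene, 60 °C, argon sparge
Reagents that add atoms: none
Why: Ring-closing metathesis of an allylic 2-substituted acrylate gives the α-substituted butenolide, since five-membered ring formation with loss of ethene is favoured over any reaction of the trisubstituted conjugated C4=C5 and C2=C3 alkenes.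

Step 15
Reactants: 27 bromomethyl butenolide alcohol
Product: 28 bromomethyl butenolide aldehyde (27 with CH2CHO in place of CH2CH2OH at C10)
Conditions: Dess–Martin periodinane, CH2Cl2, 0 °C → rt
Reagents that add atoms: none
Why: Dess–Martin oxidation is base-free, which protects the β-oxygenated aldehyde from elimination and the acidic C6–H of the butenolide from epimerisation.

Step 16
Reactants: 28 bromomethyl butenolide aldehyde
Product: 30 (4Z,6R,7R,8S,10R)-8-hydroxy macrocycle (15-O-silyl 8-deacyl target), via allylchromium dichloride 29 (not isolated)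
Conditions: CrCl2 (10 equiv), 4 Å MS, THF, rt, syringe-pump addition of 28 to about 1 mM; H2O quench
Reagents that add atoms: none
Why: Two equivalents of CrCl2 (divalent chromium) reduce the C13–Br bond of 28 to the trivalent allylchromium 29, whose γ-carbon C7 attacks the chromium-bound C8 aldehyde through a closed six-membered transition state (SE2′), so that C7–C8 forms while the double bond moves from C7=C11 to C11=C13 and unveils the α-methylene lactone. The closest known reactions are the Nozaki–Hiyama–Kishi/Barbier allylation of aldehydes with 3-(bromomethyl)furan-2(5H)-ones and the macrocyclising 2-(alkoxycarbonyl)allylations used for ten-membered germacranolide rings. The nine-membered oxonine ring (O, C3, C4, C5, C6, C7, C8, C9, C10) closes in a 9-exo-trig mode at the aldehyde carbon, and the ten-membered carbocycle that shares the new bond closes with it (10-exo-trig), the furanone and lactone rings being already in place. C7 is set by C6, because the aldehyde should reach the flat butenolide on the face anti to the C5 substituent, which gives the trans-fused (6R,7R) lactone. C8 is set by the chair transition state, because the lactone ring locks the allyl unit in the E-type geometry (C13 trans to C6 across C11=C7) without any chance of isomerisation, and with C9 equatorial this gives the anti (7R,8S) relationship and a free C8 hydroxyl. The step needs γ- over α-attack (secured by the cyclic transition state), reduction of the allylic bromide before the dienone or aldehyde (the allylic C–Br bond is by far the fastest acceptor for CrCl2), and ring closure over oligomerisation (slow addition at high dilution, helped by the cis C4=C5 alkene and the rigid 2,5-disubstituted furanone, which turn both chain ends toward each other).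

Step 17
Reactants: 30 8-hydroxy macrocycle; 20 (2E)-2-{[(tert-butyldimethylsilyl)oxy]methyl}but-2-enoic acid
Product: 31 bis(tert-butyldimethylsilyl) ether of the target
Conditions: DCC, DMAP, CH2Cl2, 0 °C → rt
Reagents that add atoms: none
Why: Steglich esterification of the single free hydroxyl (C8) occurs at oxygen with retention, and the E geometry of the acid is the stable one.

Step 18
Reactants: 31 bis(tert-butyldimethylsilyl) ether of the target
Product: 32 target CNP0104364.1
Conditions: HF·pyridine, THF, 0 °C → rt
Reagents that add atoms: none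
Why: Fluoride-mediated cleavage of the two primary allylic silyl ethers under weakly acidic conditions should spare both esters, the furanone and the three Michael acceptors.

Compound list
1 | tert-butyldimethyl(prop-2-yn-1-yloxy)silane | C#CCO[Si](C)(C)C(C)(C)C | starting material
2 | acrolein | C=CC=O | starting material
3 | lithium acetylide of 1 | [Li]C#CCO[Si](C)(C)C(C)(C)C | intermediate
4 | rac-6-[(tert-butyldimethylsilyl)oxy]hex-1-en-4-yn-3-ol | C=CC(O)C#CCO[Si](C)(C)C(C)(C)C | intermediate
5 | (3S)-6-[(tert-butyldimethylsilyl)oxy]hex-1-en-4-yn-3-ol | C=C[C@H](O)C#CCO[Si](C)(C)C(C)(C)C | intermediate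
6 | cyclic sodium alkenylalanate (five-membered ring O–Al–C4=C5–C6, two 2-methoxyethoxy groups on aluminium) | C=C[C@@H]1O[Al-](OCCOC)(OCCOC)C(CO[Si](C)(C)C(C)(C)C)=C1.[Na+] | intermediate
7 | (3S,4Z)-6-[(tert-butyldimethylsilyl)oxy]-5-iodohexa-1,4-dien-3-ol (iodine cis to the carbinol carbon) | C=C[C@H](O)/C=C(\I)CO[Si](C)(C)C(C)(C)C | intermediate
8 | (R)-citramalic acid, (2R)-2-hydroxy-2-methylbutanedioic acid | C[C@@](O)(CC(=O)O)C(=O)O | starting material
9 | 2-[(4R)-2,2,4-trimethyl-5-oxo-1,3-dioxolan-4-yl]acetic acid | C[C@]1(CC(=O)O)OC(C)(C)OC1=O | intermediate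
10 | (5R)-5-(2-hydroxyethyl)-2,2,5-trimethyl-1,3-dioxolan-4-one | C[C@]1(CCO)OC(C)(C)OC1=O | intermediate
11 | (3R)-3-hydroxy-3-methyloxolan-2-one | C[C@@]1(O)CCOC1=O | intermediate
12 | ethynylmagnesium bromide | C#C[Mg]Br | starting material
13 | (3R)-3-methyloxolane-2,3-diol (lactol, anomers, present in the flask as its aluminium alkoxide) | C[C@@]1(O)CCOC1O | intermediate
14 | (3R)-3-methylhex-5-yne-1,3,4-triol (C4 epimers) | C#CC(O)[C@](C)(O)CCO | intermediate
15 | (3R)-3-methyl-1,4-bis[(triethylsilyl)oxy]hex-5-yn-3-ol (C4 epimers) | C#CC(O[Si](CC)(CC)CC)[C@](C)(O)CCO[Si](CC)(CC)CC | intermediate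
16 | but-2-yn-1-ol | CC#CCO | starting material
17 | (E)-alkenylmagnesium chloride alkoxide (magnesium on C2, methyl cis to CH2O) | C/C=C(\CO[Mg]Cl)[Mg]Cl | intermediate
18 | (2E)-2-(hydroxymethyl)but-2-enoic acid | C/C=C(\CO)C(=O)O | intermediate
19 | tert-butyldimethylsilyl (2E)-2-{[(tert-butyldimethylsilyl)oxy]methyl}but-2-enoate | C/C=C(\CO[Si](C)(C)C(C)(C)C)C(=O)O[Si](C)(C)C(C)(C)C | intermediate
20 | (2E)-2-{[(tert-butyldimethylsilyl)oxy]methyl}but-2-enoic acid | C/C=C(\CO[Si](C)(C)C(C)(C)C)C(=O)O | intermediate
21 | (3S,4E,9R)-5-{[(tert-butyldimethylsilyl)oxy]methyl}-9-methyl-8,11-bis[(triethylsilyl)oxy]undeca-1,4-dien-6-yne-3,9-diol (6S,10R in germacrane numbering; alkyne carbon C3 cis to C6; C1 epimers) | C=C[C@H](O)/C=C(/CO[Si](C)(C)C(C)(C)C)C#CC(O[Si](CC)(CC)CC)[C@](C)(O)CCO[Si](CC)(CC)CC | intermediate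
22 | 2-(bromomethyl)acrylic acid | C=C(CBr)C(=O)O | starting material
23 | 2-(bromomethyl)acrylate ester of 21 at the C6 hydroxyl (6S,10R; C1 epimers) | C=C[C@H](OC(=O)C(=C)CBr)/C=C(/CO[Si](C)(C)C(C)(C)C)C#CC(O[Si](CC)(CC)CC)[C@](C)(O)CCO[Si](CC)(CC)CC | intermediate
24 | triol ester: 23 with free hydroxyls at C1, C8 and C10 (6S,10R; C1 epimers) | C=C[C@H](OC(=O)C(=C)CBr)/C=C(/CO[Si](C)(C)C(C)(C)C)C#CC(O)[C@](C)(O)CCO | intermediate
25 | α′-hydroxy ynone: 24 with C1 as ketone (6S,10R) | C=C[C@H](OC(=O)C(=C)CBr)/C=C(/CO[Si](C)(C)C(C)(C)C)C#CC(=O)[C@](C)(O)CCO | intermediate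
26 | (2R)-5-[(2Z,4S)-4-{[2-(bromomethyl)prop-2-enoyl]oxy}-1-[(tert-butyldimethylsilyl)oxy]hexa-2,5-dien-2-yl]-2-(2-hydroxyethyl)-2-methylfuran-3(2H)-one | C=C[C@H](OC(=O)C(=C)CBr)/C=C(/CO[Si](C)(C)C(C)(C)C)C1=CC(=O)[C@@](C)(CCO)O1 | intermediate
27 | (2R)-5-{(1Z)-1-[(2R)-4-(bromomethyl)-5-oxo-2,5-dihydrofuran-2-yl]-3-[(tert-butyldimethylsilyl)oxy]prop-1-en-2-yl}-2-(2-hydroxyethyl)-2-methylfuran-3(2H)-one | O=C1O[C@H](/C=C(/CO[Si](C)(C)C(C)(C)C)C2=CC(=O)[C@@](C)(CCO)O2)C=C1CBr | intermediate
28 | aldehyde: 27 with CH2CHO in place of CH2CH2OH on C10 (6R,10R,4Z) | O=C1O[C@H](/C=C(/CO[Si](C)(C)C(C)(C)C)C2=CC(=O)[C@@](C)(CC=O)O2)C=C1CBr | intermediate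
29 | allylchromium dichloride: 28 with CrCl2 in place of Br on C13 | O=C1O[C@H](/C=C(/CO[Si](C)(C)C(C)(C)C)C2=CC(=O)[C@@](C)(CC=O)O2)C=C1C[Cr](Cl)Cl | intermediate
30 | (4Z,6R,7R,8S,10R)-8-hydroxy macrocycle: target skeleton with free C8 hydroxyl and C15 tert-butyldimethylsilyl ether | C=C1C(=O)O[C@@H]2/C=C(/CO[Si](C)(C)C(C)(C)C)C3=CC(=O)[C@@](C)(C[C@H](O)[C@@H]12)O3 | intermediate
31 | target with both primary hydroxyls as tert-butyldimethylsilyl ethers | C=C1C(=O)O[C@@H]2/C=C(/CO[Si](C)(C)C(C)(C)C)C3=CC(=O)[C@@](C)(C[C@H](OC(=O)/C(=C/C)CO[Si](C)(C)C(C)(C)C)[C@@H]12)O3 | intermediate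
32 | CNP0104364.1 (4Z,6R,7R,8S,10R; side chain 2E) | C=C1C(=O)O[C@@H]2/C=C(/CO)C3=CC(=O)[C@@](C)(C[C@H](OC(=O)/C(=C/C)CO)[C@@H]12)O3 | target

Total step count: 18.
Longest linear sequence: 13 steps (from 8 through steps 4–7 and 10–18 to 32).

Steps most likely to fail

1. Step 16.
- Ring closure may be too slow, so that the allylchromium is protonated or couples between molecules.
- Closure through a boat, or on the C5 face of the butenolide, would mean poor facial selectivity at C7 or C8.
- The aldehyde may suffer β-elimination, and the lactone acyl group may migrate to the new C8 alkoxide.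
- Fallback, from 27: base-free borylation of the allylic bromide (B2pin2, Pd2(dba)3 as zerovalent palladium source, THF, 60 °C) would give the allylboronate alcohol F1. Dess–Martin oxidation would then give the allylboronate aldehyde F2. Intramolecular allylboration at high dilution (Sc(OTf)3 cat., toluene, rt to 60 °C) can react only through the closed chair and needs no reducing metal. It would give the cyclic borate F3, whose hydrolysis on work-up returns to the route at 30.

2. Step 14.
- The ruthenium alkylidene formed at the C7 vinyl group may fail to engage the 1,1-disubstituted, electron-poor, bromomethyl-bearing acrylate.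
- Dimerisation at the vinyl group, ionisation of the doubly allylic ester or bromine-atom transfer on heating could then take over.
- Fallback, from 26: silver-assisted hydrolysis of the bromide (AgOTf, NaHCO3, acetone–H2O; SN2 and SN2′ give the same product) would give the 2-(hydroxymethyl)acrylate ester F4. Ring-closing metathesis, now assisted by the free allylic hydroxyl, would give the 3-(hydroxymethyl)butenolide diol F5. Corey–Kim-type bromination (NBS, Me2S, CH2Cl2, −20 °C), which converts allylic but not saturated alcohols into bromides, returns to the route at 27.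

3. Step 13.
- MnO2 may cleave the C1–C10 glycol.
- The very electrophilic cross-conjugated ynone may decay before it cyclises.
- The neighbouring vinyl group may divert the gold-activated alkyne away from 5-endo-dig closure.
- Fallback, from 24: the order of events is reversed. Gold-catalysed 5-endo-dig hydroalkoxylation of the non-conjugated alkyne (Ph3PAuNTf2, THF, 0 °C), as known for 3-alkyne-1,2-diols, would give the 2,3-dihydrofuran-3-ol F6, because the usual dehydration to a furan is blocked by the quaternary C10. MnO2 oxidation of its allylic C1 carbinol then returns to the route at 26 without an ynone ever being formed.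

Further compounds
F1 | step 16 | allylboronate alcohol: 27 with pinacolboryl in place of Br on C13 (6R,10R,4Z) | O=C1O[C@H](/C=C(/CO[Si](C)(C)C(C)(C)C)C2=CC(=O)[C@@](C)(CCO)O2)C=C1CB3OC(C)(C)C(C)(C)O3
F2 | step 16 | allylboronate aldehyde: 28 with pinacolboryl in place of Br on C13 (6R,10R,4Z) | O=C1O[C@H](/C=C(/CO[Si](C)(C)C(C)(C)C)C2=CC(=O)[C@@](C)(CC=O)O2)C=C1CB3OC(C)(C)C(C)(C)O3
F3 | step 16 | cyclic borate: 30 with pinacolboryl on the C8 oxygen | C=C1C(=O)O[C@@H]2/C=C(/CO[Si](C)(C)C(C)(C)C)C3=CC(=O)[C@@](C)(C[C@H](OB4OC(C)(C)C(C)(C)O4)[C@@H]12)O3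
F4 | step 14 | 2-(hydroxymethyl)acrylate ester: 26 with OH in place of Br (6S,10R,4Z) | C=C[C@H](OC(=O)C(=C)CO)/C=C(/CO[Si](C)(C)C(C)(C)C)C1=CC(=O)[C@@](C)(CCO)O1
F5 | step 14 | 3-(hydroxymethyl)butenolide diol: 27 with OH in place of Br (6R,10R,4Z) | O=C1O[C@H](/C=C(/CO[Si](C)(C)C(C)(C)C)C2=CC(=O)[C@@](C)(CCO)O2)C=C1CO
F6 | step 13 | 2,3-dihydrofuran-3-ol: 26 with CH(OH) in place of the C1 ketone (6S,10R; C1 epimers) | C=C[C@H](OC(=O)C(=C)CBr)/C=C(/CO[Si](C)(C)C(C)(C)C)C1=CC(O)[C@@](C)(CCO)O1
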